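The pyranone ring (chromanone numbering) is disconnected at C2–C3 by a retro-Petasis–Ferrier transform: the array O1–C2–C3–C4=O is a formaldehyde aldol of an enol that ring A holds next to O1. The precursor is therefore a 4-alkylidene-4H-1,3-benzodioxine, an enol acetal in which the future spiro carbon C3 is still an sp2 carbon exocyclic to the finished benzocyclobutene. A chiral Brønsted acid ionises the acetal and returns the oxocarbenium carbon C2 to C3: one operation makes the C2–C3 bond, the C4 ketone, the pyranone ring and the quaternary spiro stereocentre. The step exploits that C3 lies α to C4 and β to O1 and carries no hydrogen.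

Key step: step 6

Atom labels: the atoms that end in the pyranone ring carry chroman-4-one numbers in all compounds (O1, C2, spiro C3, C4, C4a and C8a in ring A). The benzocyclobutene positions are primed (bicyclo[4.2.0]octa-1,3,5-triene numbering; C7' is the same atom as C3; methoxy groups on C4' and C5'). The spiro centre of the target is S.

Assumption: the sense of induction of the chiral acid in step 6 cannot be assigned in advance; the catalyst is taken as whichever enantiomer proves to give the S spiro centre.

Remark: all benzocyclobutenes are kept at or below 65 °C to avoid electrocyclic opening to o-quinodimethanes.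

Step 1
Reactants: 1 1-bromo-2,3-dimethoxybenzene; 2 1,1-diethoxyethene
Product: 5 4,5-dimethoxybicyclo[4.2.0]octa-1,3,5-trien-7-one, via 3,4-dimethoxybenzyne 3 (not isolated), via diethyl ketal 4 (not isolated)
Conditions: NaNH2, THF, 65 °C; then 1 M HCl, THF, rt
Reagents that add atoms: water, O
Why: Known aryne–ketene acetal (2+2) cycloaddition: NaNH2 removes the only hydrogen ortho to bromine, the CH2 terminus of 2 adds to the aryne carbon remote from the methoxy group so that the ketal carbon ends up next to C5'–OMe, and acid work-up hydrolyses ketal 4.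

Step 2
Reactants: 5 4,5-dimethoxybicyclo[4.2.0]octa-1,3,5-trien-7-one
Product: 6 rac-4,5-dimethoxybicyclo[4.2.0]octa-1,3,5-triene-7-carbonitrile
Conditions: TosMIC, KOt-Bu, DME, EtOH, 0 °C to rt
Reagents that add atoms: p-toluenesulfonylmethyl isocyanide (TosMIC), Cc1ccc(cc1)S(=O)(=O)C[N+]#[C-]
Why: Van Leusen reductive cyanation, which homologates a ketone to the nitrile in one step and is favoured here by the strained, non-enolisable carbonyl group; the new C7' centre is racemic and is erased in step 5.

Step 3
Reactants: 6 rac-4,5-dimethoxybicyclo[4.2.0]octa-1,3,5-triene-7-carbonitrile; 7 1,3,5-trimethoxybenzene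
Product: 9 rac-(4,5-dimethoxybicyclo[4.2.0]octa-1,3,5-trien-7-yl)(2,4,6-trimethoxyphenyl)methanone, via ketiminium chloride 8 (not isolated)
Conditions: ZnCl2, HCl (gas), Et2O, 0 °C; then H2O, 60 °C
Reagents that add atoms: water, O
Why: Houben–Hoesch acylation: the nitrilium chloride of 6 attacks the strongly activated, threefold symmetric arene 7, so that only one regioisomer can form, and ketiminium salt 8 is hydrolysed on warming with water.

Step 4
Reactants: 9 rac-(4,5-dimethoxybicyclo[4.2.0]octa-1,3,5-trien-7-yl)(2,4,6-trimethoxyphenyl)methanone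
Product: 10 rac-(4,5-dimethoxybicyclo[4.2.0]octa-1,3,5-trien-7-yl)(2-hydroxy-4,6-dimethoxyphenyl)methanone
Conditions: BCl3, CH2Cl2, −78 to 0 °C; then H2O
Reagents that add atoms: none
Why: Chelation-controlled ether cleavage: BCl3 binds the ketone oxygen and cleaves only a methoxy group ortho to the carbonyl group, the two such groups of ring A being equivalent and the ethers of the benzocyclobutene arene lying out of reach.

Step 5
Reactants: 10 rac-(4,5-dimethoxybicyclo[4.2.0]octa-1,3,5-trien-7-yl)(2-hydroxy-4,6-dimethoxyphenyl)methanone
Product: 12 (Z)-4-(4,5-dimethoxybicyclo[4.2.0]octa-1,3,5-trien-7-ylidene)-5,7-dimethoxy-4H-1,3-benzodioxine, via chloromethyl ether 11 (not isolated)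
Conditions: BrCH2Cl, Cs2CO3, DMF, 50 °C
Reagents that add atoms: bromochloromethane, ClCBr
Why: Phenoxide alkylation by the bromide end of BrCH2Cl gives α-chloro ether 11, a hard electrophile that the neighbouring ketone (enolate) oxygen captures in a six-membered closure with loss of the proton on C3 (C7'), a cyclic case of enolate O-alkoxymethylation; the C3 stereocentre disappears and the Z isomer, with ring A cis to the small CH2 group, is expected.

Step 6
Reactants: 12 (Z)-4-(4,5-dimethoxybicyclo[4.2.0]octa-1,3,5-trien-7-ylidene)-5,7-dimethoxy-4H-1,3-benzodioxine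
Product: 14 (S)-4',5,5',7-tetramethoxyspiro[chromane-3,7'-bicyclo[4.2.0]octa[1,3,5]trien]-4-one, via oxocarbenium enol ion pair 13 (not isolated)
Conditions: N-triflylphosphoramide of 3,3'-bis(2,4,6-triisopropylphenyl)-1,1'-bi-2-naphthol (10 mol %, the enantiomer that gives 14), 5 Å molecular sieves, toluene, −20 °C
Reagents that add atoms: none
Why: Proposed new method: the acid should ionise the acetal bond between C2 and the enol oxygen on C4 of 12 to the ring-A aryloxymethyl oxocarbenium ion and the enol of the C4 ketone, held as hydrogen-bonded chiral ion pair 13, which recombines at carbon in a net 1,3 O-to-C shift. The closest known reaction types are the Petasis–Ferrier rearrangement of 4-methylene-1,3-dioxanes to tetrahydropyran-4-ones with achiral aluminium Lewis acids and the chiral phosphoric acid catalysed aza-Petasis–Ferrier rearrangement, supported by Brønsted acid enol catalysis that gives α-aryl quaternary ketones. The pyranone ring closes in a 6-(enolendo)-endo-trig mode, enol carbon C3 attacking oxocarbenium carbon C2, so that the C2–C3 bond, the C4 carbonyl group and the spiro centre arise together. The spiro stereocentre is controlled by the catalyst anion, which binds the enol O–H and the cation in its binaphthyl pocket and leaves one enol face open to C2. The step needs C- over O-recombination and freedom from hydrolysis: C-attack is irreversible whereas O-attack only returns 12, and the sieves keep water out. Because C2 stays bound to ring A through O1, no free formaldehyde equivalent can reach the electron-rich arenes, and the product, having no hydrogen on C3, cannot racemise by enolisation.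

Compound list
1 | 1-bromo-2,3-dimethoxybenzene | COc1cccc(Br)c1OC | starting material
2 | 1,1-diethoxyethene (ketene diethyl acetal) | CCOC(=C)OCC | starting material
3 | 3,4-dimethoxybenzyne (1,2-didehydro-3,4-dimethoxybenzene) | COC1=C(OC)C#CC=C1 | intermediate (not isolated)
4 | 7,7-diethoxy-4,5-dimethoxybicyclo[4.2.0]octa-1,3,5-triene | CCOC1(OCC)Cc2ccc(OC)c(OC)c21 | intermediate (not isolated)
5 | 4,5-dimethoxybicyclo[4.2.0]octa-1,3,5-trien-7-one | O=C1Cc2ccc(OC)c(OC)c21 | intermediate
6 | rac-4,5-dimethoxybicyclo[4.2.0]octa-1,3,5-triene-7-carbonitrile | N#CC1Cc2ccc(OC)c(OC)c21 | intermediate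
7 | 1,3,5-trimethoxybenzene | COc1cc(OC)cc(OC)c1 | starting material
8 | rac-(4,5-dimethoxybicyclo[4.2.0]octa-1,3,5-trien-7-yl)(2,4,6-trimethoxyphenyl)methaniminium chloride | COc1cc(OC)c(c(OC)c1)C(=[NH2+])C1Cc2ccc(OC)c(OC)c21.[Cl-] | intermediate (not isolated)
9 | rac-(4,5-dimethoxybicyclo[4.2.0]octa-1,3,5-trien-7-yl)(2,4,6-trimethoxyphenyl)methanone | COc1cc(OC)c(c(OC)c1)C(=O)C1Cc2ccc(OC)c(OC)c21 | intermediate
10 | rac-(4,5-dimethoxybicyclo[4.2.0]octa-1,3,5-trien-7-yl)(2-hydroxy-4,6-dimethoxyphenyl)methanone | COc1cc(O)c(c(OC)c1)C(=O)C1Cc2ccc(OC)c(OC)c21 | intermediate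
11 | rac-[2-(chloromethoxy)-4,6-dimethoxyphenyl](4,5-dimethoxybicyclo[4.2.0]octa-1,3,5-trien-7-yl)methanone | COc1cc(OCCl)c(c(OC)c1)C(=O)C1Cc2ccc(OC)c(OC)c21 | intermediate (not isolated)
12 | (Z)-4-(4,5-dimethoxybicyclo[4.2.0]octa-1,3,5-trien-7-ylidene)-5,7-dimethoxy-4H-1,3-benzodioxine | COc1cc(OC)c2c(c1)OCO/C2=C1/Cc3ccc(OC)c(OC)c31 | intermediate
13 | cation of the ion pair: (Z)-enol of the C4 ketone carrying the O1-methylidene oxonium group on ring A (counter-ion: catalyst anion) | C=[O+]c1cc(OC)cc(OC)c1/C(O)=C1\Cc2ccc(OC)c(OC)c21 | intermediate (not isolated)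
14 | (S)-4',5,5',7-tetramethoxyspiro[chromane-3,7'-bicyclo[4.2.0]octa[1,3,5]trien]-4-one | COc1cc(OC)c2c(c1)OC[C@@]1(Cc3ccc(OC)c(OC)c31)C2=O | target

Total step count: 6
Longest linear sequence: 6 steps (from 1 to 14)

Steps most likely to fail

Step 6 (bears the label). The ion pair may recombine with poor facial selectivity, or the acid may only protonate the enol carbon, so that traces of water hydrolyse the acetal instead of rearranging it. The fallback uses known chemistry, sets out from hydroxy ketone 10 and comes back at target 14. Double silylation of 10 (Me3SiCl, NEt3, NaI, MeCN) would give the bis(trimethylsilyl) enol ether F1. A Mukaiyama aldol reaction with aqueous formaldehyde under Sc(OTf)3 and (S,S)-6,6'-bis(1-hydroxy-2,2-dimethylpropyl)-2,2'-bipyridine (DME–H2O, −20 °C), a known catalytic asymmetric hydroxymethylation of silicon enolates that forms quaternary centres, would set the spiro carbon and, after loss of the aryl silyl ether on work-up, give the hydroxymethyl ketone F2. An intramolecular Mitsunobu etherification (PPh3, DIAD, THF, 0 °C) would then close the O1–C2 bond and give 14; the pyranone is still the last ring closed, with the stereocentre set one step earlier.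

Step 5. The chloromethyl ether may close on carbon, which would give the chromanone as a racemate, or react with a second phenoxide to a diaryl formal. The fallback reaches enol acetal 12 by olefination, sets out from ketone 5 and comes back at 12. 2-Hydroxy-4,6-dimethoxybenzoic acid F3 (purchased) would be converted with CH2Br2 and K3PO4 (DMF, 80 °C) into the benzodioxinone F4. This would be reduced and acetylated in one pot (i-Bu2AlH, CH2Cl2, −78 °C; then Ac2O, pyridine, DMAP) to the acetoxy acetal F5, and an Arbuzov-type substitution with P(OEt)3 and BF3·OEt2 would give the phosphonate F6. Its lithium salt (LiN(i-Pr)2, THF, −78 °C to rt) would be condensed with ketone 5 in a Horner–Wadsworth–Emmons reaction, which forms the exocyclic C3=C4 bond without any enolate and gives 12.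

Step 2. The base may open the strained four-membered ketone faster than the TosMIC adduct is converted into the nitrile. The fallback sets out from ketone 5 and comes back at ketone 9. A Wittig reaction with Ph3P=CHOMe (from the phosphonium chloride and KN(SiMe3)2, THF, 0 °C), which involves no free alkoxide, would give the enol ether F7, and mild acid hydrolysis (aqueous HCO2H, THF, rt) the aldehyde F8. Addition of 2,4,6-trimethoxyphenyllithium (from 7 and n-BuLi, THF, −78 °C) would give the carbinol F9, and Dess–Martin oxidation would give 9, so that the nitrile and the Hoesch step are both bypassed.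

Further compounds
F1 | step 6 | (Z)-bis(trimethylsilyl) derivative of 10: trimethylsilyl enol ether of the ketone with the ring-A hydroxyl as trimethylsilyl ether | COc1cc(O[Si](C)(C)C)c(c(OC)c1)/C(O[Si](C)(C)C)=C1\Cc2ccc(OC)c(OC)c21
F2 | step 6 | (S)-[7-(hydroxymethyl)-4,5-dimethoxybicyclo[4.2.0]octa-1,3,5-trien-7-yl](2-hydroxy-4,6-dimethoxyphenyl)methanone | OC[C@@]1(Cc2ccc(OC)c(OC)c21)C(=O)c1c(O)cc(OC)cc1OC
F3 | step 5 | 2-hydroxy-4,6-dimethoxybenzoic acid (purchased) | COc1cc(O)c(C(=O)O)c(OC)c1
F4 | step 5 | 5,7-dimethoxy-4H-1,3-benzodioxin-4-one | COc1cc(OC)c2c(c1)OCOC2=O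
F5 | step 5 | rac-5,7-dimethoxy-4H-1,3-benzodioxin-4-yl acetate | COc1cc(OC)c2c(c1)OCOC2OC(C)=O
F6 | step 5 | rac-diethyl (5,7-dimethoxy-4H-1,3-benzodioxin-4-yl)phosphonate | CCOP(=O)(OCC)C1OCOc2cc(OC)cc(OC)c21
F7 | step 2 | 7-(methoxymethylidene)-4,5-dimethoxybicyclo[4.2.0]octa-1,3,5-triene (E/Z mixture) | COC=C1Cc2ccc(OC)c(OC)c21
F8 | step 2 | rac-4,5-dimethoxybicyclo[4.2.0]octa-1,3,5-triene-7-carbaldehyde | O=CC1Cc2ccc(OC)c(OC)c21
F9 | step 2 | (4,5-dimethoxybicyclo[4.2.0]octa-1,3,5-trien-7-yl)(2,4,6-trimethoxyphenyl)methanol (racemic diastereomer mixture) | COc1cc(OC)c(c(OC)c1)C(O)C1Cc2ccc(OC)c(OC)c21
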